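Which of these flasks, alike in what they are charged but not in when it goes in, ends with the most isomer of the product?

| flask | starting material | reagent | time | remark |
|---|---|---|---|---|
| Friday's | 5.0 mM (fed, over 12 s) | 2.50 equiv | 20 s | all else is in the flask from the start; the feed brings no volume worth counting |
| Tuesday's | 5.0 mM | 2.50 equiv | 20 s | everything together at the start |
| Saturday's | 5.0 mM | 2.50 equiv (in portions, 2, over 12 s) | 20 s | first portion at the start, last at 12 s |
| Wednesday's | 5.0 mM | 2.50 equiv (fed, over 12 s) | 20 s | all else is in the flask from the start; the feed brings no volume worth counting |

    starting material + reagent → first product (k1 = 206 M⁻¹ s⁻¹)
    reagent + first product ⇌ double product (K2 = 344 M⁻¹, k2 = 661 M⁻¹ s⁻¹)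
    double product ⇌ isomer of the product (K3 = 1.89, k3 = 0.0380 s⁻¹)
    reagent ⇌ dormant form (K4 = 0.24, k4 = 0.144 s⁻¹)

- which flask leads in amount of isomer of the product, in percent of the starting material charged ("all alike" within 1.5 percentage points) (Friday's / Tuesday's / Saturday's / Wednesday's / all alike)
- how much isomer of the product is there at the end, in percent of the starting material charged: Friday's
- how much isomer of the product is there at the end, in percent of the starting material charged: Tuesday's
- how much isomer of the product is there at the end, in percent of the starting material charged: Saturday's
- how much isomer of the product is there at the end, in percent of the starting material charged: Wednesday's

We set Tuesday's beside Saturday's, which has the same charges and differs in the timing of the reagent. The isomerisation has a relaxation half-life of 11.9 s in Saturday's, longer than the 0.084 s forward half-life of first product with reagent in Tuesday's and the 0.932 s relaxation half-life of reagent and dormant form in Saturday's, so we take it as the rate-limiting step for the isomer of the product and let double product and dormant form stand balanced with reagent. Double product over first product is then 344 M⁻¹ times the reagent concentration. We call this ratio the split, and it passes unity when reagent stands at 23.3% of its own charge, the crossing.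

We reckon that Tuesday's pays one equivalent for first product and, taken over the run, about 0.5 for double product with its isomer, and that after the dormant form's share it keeps 32.3% of its reagent, above the crossing. The split is therefore 1.39, and the reversible isomerisation running on that split gives 29.8% isomer of the product at the end.

Saturday's first portion spares 0.250 equivalents once first product is made, which by our reckoning leaves about 3.38% of the whole reagent charge as reagent, below the crossing. Its split of 0.145 gives us an estimate of 5.78% isomer by 12 s. We apply Tuesday's split for the remaining time, which brings our estimate for Saturday's to 19.1%, less than our figure for Tuesday's because in this reckoning those first seconds pass below the crossing.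

The forecast names Tuesday's, with Tuesday's 28%, Friday's 23%, Saturday's 20% and Wednesday's 20%, holding that the isomerisation “simply integrates how much double product is present over time”. Our Tuesday's stands above its figure and our Saturday's below.

The simulation puts Tuesday's first: Tuesday's 27.8%, Friday's 21.9%, Wednesday's 20.9%, Saturday's 18.9%. Saturday's reagent read 4.02% just before the last addition, under the crossing, and 28.0% at the end, over it. A neighbour of Saturday's with 20 mM of starting material, at the same equivalents, has its crossing at 5.81%. The same reckoning gives splits of 0.212 and then 5.55, and 26.3% isomer; that flask ends with reagent at 21.3% of its charge and 25.6% isomer of the product.

(The constants were drawn at random within sensible limits; what happens was integrated by code.)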